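**Retrosynthetic overview**
1. Target 18 ⇒ chromanol 10 + pyranone 15 + one CH2 unit; the methylene bridge is made last.
2. 10 ⇒ chroman-3-one 9 (enantioselective C=O reduction sets C3) ⇒ 3-nitro-2H-chromene 7 (masked ketone).
3. 7 ⇒ formylphloroacetophenone 3 + nitroalkene 4: the nitronate carbon (an acyl anion equivalent, later the C3 carbonyl) attacks the formyl carbon C4, and the same operation closes O1–C2.
4. 15 ⇒ dianion of methyl 3-oxopentanoate + a propanoyl unit, then lactonisation.
5. Ring order: benzene ring bought; pyran ring (step 2); pyranone ring (step 6, separately); the two halves are joined in step 7.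

Assumption: the stereodescriptor of the target SMILES is read as 3R at the carbinol carbon of the chromane, and 2-methyl-1-nitroprop-1-ene is taken as a catalogue reagent.

**Step 1**
Reactants: 1 1-(2,4,6-trihydroxyphenyl)ethan-1-one
Product: 3 3-acetyl-2,4,6-trihydroxybenzaldehyde, via aryl iminium chloride 2 (not isolated)
Conditions: POCl3 (1.1 equiv), DMF (1.5 equiv), EtOAc, 0 °C to rt; then H2O, 60 °C
Reagents that add atoms: N,N-dimethylformamide, CN(C)C=O (formyl C and H); water, O (carbonyl O)
Why: Vilsmeier–Haack formylation, in which the phloroglucinol ring is far more nucleophilic than the acetyl enol and the first formyl group deactivates the ring against a second one.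

**Step 2**
Reactants: 3 3-acetyl-2,4,6-trihydroxybenzaldehyde, 4 2-methyl-1-nitroprop-1-ene
Product: 7 1-(5,7-dihydroxy-2,2-dimethyl-3-nitro-2H-chromen-6-yl)ethan-1-one, via aryloxy nitronate 5 (not isolated), via nitro aldol 6 (not isolated)
Conditions: 4 (3 equiv), 1,4-diazabicyclo[2.2.2]octane (DABCO, 1 equiv), 4 Å molecular sieves, MeCN, 60 °C
Reagents that add atoms: none
Why: oxa-Michael–Henry–dehydration annulation (the 3-nitro-2H-chromene synthesis from salicylaldehydes and nitroalkenes), in which the 6-OH (para to the acetyl group, not held in the acetyl chelate) adds to 4 and the resulting nitronate 5, an acyl anion equivalent at the future C3, closes on the formyl carbon C4 before water is lost, so no stereocentre remains.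

**Step 3**
Reactants: 7 1-(5,7-dihydroxy-2,2-dimethyl-3-nitro-2H-chromen-6-yl)ethan-1-one
Product: 9 6-acetyl-5,7-dihydroxy-2,2-dimethylchroman-3-one, via ketimine 8 (not isolated)
Conditions: Fe powder (6 equiv), AcOH/H2O 4:1, 80 °C, N2
Reagents that add atoms: water, O (the C3 carbonyl O)
Why: reductive Nef reaction, as in the Fe/acid conversion of aryl-2-nitropropenes to arylacetones, in which the conjugated nitroalkene is reduced to the enamine/ketimine 8 and hydrolysed to the C3 ketone while the chelated aryl ketone is untouched.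

**Step 4**
Reactants: 9 6-acetyl-5,7-dihydroxy-2,2-dimethylchroman-3-one
Product: 10 1-[(3R)-3,5,7-trihydroxy-2,2-dimethyl-3,4-dihydro-2H-chromen-6-yl]ethan-1-one
Conditions: NADPH-dependent ketoreductase selected from a commercial panel for Si-face hydride delivery (Lactobacillus kefir alcohol dehydrogenase type), NADP+ (cat.), propan-2-ol, phosphate buffer pH 7, DMSO (10% v/v), 30 °C
Reagents that add atoms: none
Why: biocatalytic asymmetric ketone reduction, in which the enzyme pocket distinguishes the quaternary C2 side from the benzylic CH2 side and NADPH adds hydride to the Si face of C3=O to give the 3R alcohol, while the hindered, chelated aryl ketone is not a substrate.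

**Step 5**
Reactants: 11 methyl 3-oxopentanoate, 12 N-methoxy-N-methylpropanamide
Product: 14 methyl 4-methyl-3,5-dioxoheptanoate, via ester dianion 13 (not isolated)
Conditions: NaH (1.1 equiv), THF, 0 °C; n-BuLi (1.05 equiv), −10 °C; 12, −78 °C to 0 °C; aq. HCl
Reagents that add atoms: none
Why: Huckin–Weiler dianion chemistry, in which the more basic γ-carbon of 13 is acylated (Claisen-type) by the Weinreb amide without over-addition; the new C4 centre is racemic and is lost in step 6.

**Step 6**
Reactants: 14 methyl 4-methyl-3,5-dioxoheptanoate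
Product: 15 6-ethyl-4-hydroxy-5-methyl-2H-pyran-2-one
Conditions: 1,8-diazabicyclo[5.4.0]undec-7-ene (DBU, 1.2 equiv), toluene, reflux; then 1 M HCl
Reagents that add atoms: none
Why: base-mediated lactonisation of a 3,5-dioxo ester, in which the enol oxygen of the 5-oxo group attacks the ester, methanol leaves and the aromatic 4-hydroxy-2-pyranone forms.

**Step 7**
Reactants: 10 1-[(3R)-3,5,7-trihydroxy-2,2-dimethyl-3,4-dihydro-2H-chromen-6-yl]ethan-1-one, 15 6-ethyl-4-hydroxy-5-methyl-2H-pyran-2-one
Product: 18 3-{[(3R)-6-acetyl-3,5,7-trihydroxy-2,2-dimethyl-3,4-dihydro-2H-chromen-8-yl]methyl}-6-ethyl-4-hydroxy-5-methyl-2H-pyran-2-one (target), via pyranone Mannich base 16 (not isolated), via methylidene pyrandione 17 (not isolated)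
Conditions: 15, [Me2N=CH2]I (1.05 equiv), CHCl3, rt, 1 h; then 10, 50 °C
Reagents that add atoms: N,N-dimethylmethylideneiminium iodide (Eschenmoser's salt), C=[N+](C)C.[I-] (the bridging CH2)
Why: Mannich reaction at C3 of the pyranone, loss of dimethylamine to the methylidene pyrandione 17 and Friedel–Crafts-type Michael addition of C8 of 10 (its only free ring carbon), the established way to methylene-bridged pyranone–acylphloroglucinols; C3 is not touched.

**Compound list**
1 | 1-(2,4,6-trihydroxyphenyl)ethan-1-one (phloroacetophenone) | CC(=O)c1c(O)cc(O)cc1O | starting material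
2 | N-[(3-acetyl-2,4,6-trihydroxyphenyl)methylidene]-N-methylmethanaminium chloride | CC(=O)c1c(O)cc(O)c(C=[N+](C)C)c1O.[Cl-] | intermediate
3 | 3-acetyl-2,4,6-trihydroxybenzaldehyde | CC(=O)c1c(O)cc(O)c(C=O)c1O | intermediate
4 | 2-methyl-1-nitroprop-1-ene | CC(C)=C[N+](=O)[O-] | starting material
5 | nitronate of 3-acetyl-2,4-dihydroxy-6-[(2-methyl-1-nitropropan-2-yl)oxy]benzaldehyde, DABCO-H+ salt | CC(=O)c1c(O)cc(OC(C)(C)C=[N+]([O-])[O-])c(C=O)c1O.C1C[NH+]2CCN1CC2 | intermediate
6 | 1-(4,5,7-trihydroxy-2,2-dimethyl-3-nitro-3,4-dihydro-2H-chromen-6-yl)ethan-1-one (diastereomer mixture, centres lost on dehydration) | CC(=O)c1c(O)cc2OC(C)(C)C([N+](=O)[O-])C(O)c2c1O | intermediate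
7 | 1-(5,7-dihydroxy-2,2-dimethyl-3-nitro-2H-chromen-6-yl)ethan-1-one | CC(=O)c1c(O)cc2OC(C)(C)C([N+](=O)[O-])=Cc2c1O | intermediate
8 | 1-(5,7-dihydroxy-3-imino-2,2-dimethyl-3,4-dihydro-2H-chromen-6-yl)ethan-1-one | CC(=O)c1c(O)cc2OC(C)(C)C(=N)Cc2c1O | intermediate
9 | 6-acetyl-5,7-dihydroxy-2,2-dimethylchroman-3-one | CC(=O)c1c(O)cc2OC(C)(C)C(=O)Cc2c1O | intermediate
10 | 1-[(3R)-3,5,7-trihydroxy-2,2-dimethyl-3,4-dihydro-2H-chromen-6-yl]ethan-1-one | CC(=O)c1c(O)cc2OC(C)(C)[C@H](O)Cc2c1O | intermediate
11 | methyl 3-oxopentanoate | CCC(=O)CC(=O)OC | starting material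
12 | N-methoxy-N-methylpropanamide | CCC(=O)N(C)OC | starting material
13 | sodium lithium 2,4-dianion of methyl 3-oxopentanoate | C[CH-]C(=O)[CH-]C(=O)OC.[Na+].[Li+] | intermediate
14 | methyl 4-methyl-3,5-dioxoheptanoate (racemic) | CCC(=O)C(C)C(=O)CC(=O)OC | intermediate
15 | 6-ethyl-4-hydroxy-5-methyl-2H-pyran-2-one | CCc1oc(=O)cc(O)c1C | intermediate
16 | 3-[(dimethylamino)methyl]-6-ethyl-4-hydroxy-5-methyl-2H-pyran-2-one hydroiodide | CCc1oc(=O)c(C[NH+](C)C)c(O)c1C.[I-] | intermediate
17 | 6-ethyl-5-methyl-3-methylidene-2H-pyran-2,4(3H)-dione | CCC1=C(C)C(=O)C(=C)C(=O)O1 | intermediate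
18 | 3-{[(3R)-6-acetyl-3,5,7-trihydroxy-2,2-dimethyl-3,4-dihydro-2H-chromen-8-yl]methyl}-6-ethyl-4-hydroxy-5-methyl-2H-pyran-2-one | CCc1oc(=O)c(Cc2c(O)c(C(C)=O)c(O)c3c2OC(C)(C)[C@H](O)C3)c(O)c1C | target

**Step count and risks**
Total steps: 7. Longest linear sequence: 5 (steps 1, 2, 3, 4 and 7).

Steps most likely to fail:

Step 2. The phenoxide of 3 is a weak nucleophile and 4 is a hindered acceptor. Amine bases can also move the double bond of 4 out of conjugation. Closure through the 2-OH would give the 8-acetyl regioisomer. The fallback makes the same nitronate C–C bond on an o-quinone methide instead of on the aldehyde; it sets out from 1 and comes back at 9. Mannich reaction of 1 with [Me2N=CH2]I gives 1-{3-[(dimethylamino)methyl]-2,4,6-trihydroxyphenyl}ethan-1-one F1. Heating F1 with 4 and DBU in MeCN at 80 °C expels dimethylamine; the o-quinone methide is attacked at its CH2 by the allyl nitronate of 4 through the nitro-bearing carbon, giving 1-[2,4,6-trihydroxy-3-(3-methyl-2-nitrobut-3-en-1-yl)phenyl]ethan-1-one F2. The same base moves the double bond into conjugation to give 1-[2,4,6-trihydroxy-3-(3-methyl-2-nitrobut-2-en-1-yl)phenyl]ethan-1-one F3, which closes by reversible 6-endo oxa-Michael addition to 1-(5,7-dihydroxy-2,2-dimethyl-3-nitro-3,4-dihydro-2H-chromen-6-yl)ethan-1-one F4; the reversibility lets the ring oxygen equilibrate between the two possible positions. Nef reaction of F4 (NaOMe, MeOH; then aqueous TiCl3/NH4OAc) gives 9.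

Step 3. Iron reduction may stop at the oxime or run on to the 3-amine, and 9 is easily oxidised at C4. The fallback sets out from 7 and comes back at 9. SnCl2·2H2O in EtOAc at rt stops at 1-[5,7-dihydroxy-3-(hydroxyimino)-2,2-dimethyl-3,4-dihydro-2H-chromen-6-yl]ethan-1-one F5. Buffered aqueous TiCl3 (NH4OAc, THF) then cleaves the N–O bond and the imine hydrolyses to 9.

Step 4. A ketone flanked by a quaternary carbon may be accepted slowly or with low selectivity, and the facial preference has to be found by screening. The fallback sets out from 9 and comes back at 10. NaBH4 in MeOH at 0 °C gives racemic 1-(3,5,7-trihydroxy-2,2-dimethyl-3,4-dihydro-2H-chromen-6-yl)ethan-1-one F6. Preparative chiral supercritical-fluid chromatography on an amylose tris(3,5-dimethylphenylcarbamate) phase gives 10 and leaves 1-[(3S)-3,5,7-trihydroxy-2,2-dimethyl-3,4-dihydro-2H-chromen-6-yl]ethan-1-one F7, which is set aside.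

**Further compounds**
F1 | step 2 | 1-{3-[(dimethylamino)methyl]-2,4,6-trihydroxyphenyl}ethan-1-one | CC(=O)c1c(O)cc(O)c(CN(C)C)c1O
F2 | step 2 | 1-[2,4,6-trihydroxy-3-(3-methyl-2-nitrobut-3-en-1-yl)phenyl]ethan-1-one (racemic) | CC(=O)c1c(O)cc(O)c(CC(C(C)=C)[N+](=O)[O-])c1O
F3 | step 2 | 1-[2,4,6-trihydroxy-3-(3-methyl-2-nitrobut-2-en-1-yl)phenyl]ethan-1-one | CC(=O)c1c(O)cc(O)c(CC(=C(C)C)[N+](=O)[O-])c1O
F4 | step 2 | 1-(5,7-dihydroxy-2,2-dimethyl-3-nitro-3,4-dihydro-2H-chromen-6-yl)ethan-1-one (racemic) | CC(=O)c1c(O)cc2OC(C)(C)C([N+](=O)[O-])Cc2c1O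
F5 | step 3 | 1-[5,7-dihydroxy-3-(hydroxyimino)-2,2-dimethyl-3,4-dihydro-2H-chromen-6-yl]ethan-1-one | CC(=O)c1c(O)cc2OC(C)(C)C(=NO)Cc2c1O
F6 | step 4 | racemic 1-(3,5,7-trihydroxy-2,2-dimethyl-3,4-dihydro-2H-chromen-6-yl)ethan-1-one | CC(=O)c1c(O)cc2OC(C)(C)C(O)Cc2c1O
F7 | step 4 | 1-[(3S)-3,5,7-trihydroxy-2,2-dimethyl-3,4-dihydro-2H-chromen-6-yl]ethan-1-one | CC(=O)c1c(O)cc2OC(C)(C)[C@@H](O)Cc2c1O
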